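**Retrosynthetic overview**
- The free (S)-hydroperoxide is unmasked last from a monoperoxyketal, after the C5 carbinol has been oxidised to the β,γ-unsaturated enone.
- The C–OO bond comes from SN2 inversion of an (R)-secondary allylic mesylate by 2-methoxyprop-2-yl hydroperoxide.
- The aryl ether comes from opening an (R)-terminal vinyl epoxide at CH2 with methyl vanillate.
- The key C4–C5 bond comes from Hosomi–Sakurai allylation of 3-methylbut-2-enal by a chiral 2-substituted allylsilane, made from methyl (S)-glycerate acetonide (the only source of chirality).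
- No ring is built: the arene is bought, and the only ring made on the way is a transient oxirane.

Assumption: the SMILES encodes (S) at the hydroperoxide carbon; the C5 carbinol made in step 2 is carried as an epimer mixture because it is later oxidised to the ketone.

**Step 1**
Reactants: 1 methyl (4S)-2,2-dimethyl-1,3-dioxolane-4-carboxylate; 2 (trimethylsilyl)methylmagnesium chloride
Product: 4 (4R)-2,2-dimethyl-4-[3-(trimethylsilyl)prop-1-en-2-yl]-1,3-dioxolane, via bis(silylmethyl)carbinol 3 (not isolated)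
Conditions: CeCl3 (anhydrous, 3 equiv), 2 (3 equiv), THF, –78 °C → rt; aq. NH4Cl; then SiO2, CH2Cl2, rt
Reagents that add atoms: none
Why: Bunnelle-type allylsilane synthesis, in which the non-basic organocerium reagent adds twice to the ester without epimerising the α-stereocentre (carried over unchanged from 1) and the β-hydroxysilane then undergoes Peterson elimination.

**Step 2**
Reactants: 4 (4R)-2,2-dimethyl-4-[3-(trimethylsilyl)prop-1-en-2-yl]-1,3-dioxolane; 5 3-methylbut-2-enal
Product: 6 2-[(4R)-2,2-dimethyl-1,3-dioxolan-4-yl]-6-methylhepta-1,5-dien-4-ol (C4 epimer mixture)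
Conditions: BF3·OEt2 (1.2 equiv), CH2Cl2, –78 °C; then aq. NaHCO3
Reagents that add atoms: none
Why: Hosomi–Sakurai carbonyl allylation, in which the BF3-activated enal is attacked 1,2 by the terminal CH2 of the symmetrical 2-substituted allylsilane to forge the C4–C5 bond; the new carbinol centre forms unselectively and is later oxidised away.

**Step 3**
Reactants: 6 2-[(4R)-2,2-dimethyl-1,3-dioxolan-4-yl]-6-methylhepta-1,5-dien-4-ol
Product: 7 tert-butyl({2-[(4R)-2,2-dimethyl-1,3-dioxolan-4-yl]-6-methylhepta-1,5-dien-4-yl}oxy)diphenylsilane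
Conditions: TBDPSCl, imidazole, DMAP (cat.), DMF, rt
Reagents that add atoms: tert-butyl(chloro)diphenylsilane (TBDPSCl), CC(C)(C)[Si](Cl)(c1ccccc1)c1ccccc1
Why: Silylation of the secondary alcohol gives an ether that survives the acid, base and peroxide-anion steps ahead and is removed by fluoride.

**Step 4**
Reactants: 7 tert-butyl({2-[(4R)-2,2-dimethyl-1,3-dioxolan-4-yl]-6-methylhepta-1,5-dien-4-yl}oxy)diphenylsilane
Product: 8 (2R)-5-[(tert-butyldiphenylsilyl)oxy]-7-methyl-3-methylideneoct-6-ene-1,2-diol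
Conditions: AcOH/THF/H2O (3:1:1), 40 °C
Reagents that add atoms: none
Why: Acid-catalysed acetal hydrolysis removes the terminal acetonide while the bulky TBDPS ether and both alkenes stay intact, and no bond at the stereocentre is broken.

**Step 5**
Reactants: 8 (2R)-5-[(tert-butyldiphenylsilyl)oxy]-7-methyl-3-methylideneoct-6-ene-1,2-diol
Product: 9 (2R)-5-[(tert-butyldiphenylsilyl)oxy]-2-hydroxy-7-methyl-3-methylideneoct-6-en-1-yl 4-methylbenzenesulfonate
Conditions: TsCl (1.05 equiv), Bu2SnO (2 mol%), Et3N, CH2Cl2, 0 °C → rt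
Reagents that add atoms: 4-methylbenzenesulfonyl chloride (TsCl), Cc1ccc(cc1)S(=O)(=O)Cl
Why: Tin-catalysed (stannylene acetal) regioselective sulfonylation picks the primary hydroxyl of the 1,2-diol.

**Step 6**
Reactants: 9 (2R)-5-[(tert-butyldiphenylsilyl)oxy]-2-hydroxy-7-methyl-3-methylideneoct-6-en-1-yl 4-methylbenzenesulfonate
Product: 10 tert-butyl({6-methyl-2-[(2R)-oxiran-2-yl]hepta-1,5-dien-4-yl}oxy)diphenylsilane
Conditions: K2CO3, MeOH, 0 °C → rt
Reagents that add atoms: none
Why: Intramolecular Williamson etherification of the alkoxide onto the primary tosylate closes the oxirane with retention, because the C–O bond at the stereocentre is not broken.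

**Step 7**
Reactants: 10 tert-butyl({6-methyl-2-[(2R)-oxiran-2-yl]hepta-1,5-dien-4-yl}oxy)diphenylsilane; 11 methyl 4-hydroxy-3-methoxybenzoate (methyl vanillate)
Product: 12 methyl 4-{[(2R)-5-[(tert-butyldiphenylsilyl)oxy]-2-hydroxy-7-methyl-3-methylideneoct-6-en-1-yl]oxy}-3-methoxybenzoate
Conditions: 11 (1.3 equiv), K2CO3 (0.2 equiv), DMF, 70 °C
Reagents that add atoms: none
Why: Base-catalysed SN2 ring opening of the terminal epoxide by the phenoxide at the unhindered CH2 forms the aryl ether and frees the (R)-secondary allylic alcohol without touching the stereocentre.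

**Step 8**
Reactants: 12 methyl 4-{[(2R)-5-[(tert-butyldiphenylsilyl)oxy]-2-hydroxy-7-methyl-3-methylideneoct-6-en-1-yl]oxy}-3-methoxybenzoate
Product: 13 methyl 4-{[(2R)-5-[(tert-butyldiphenylsilyl)oxy]-2-(methanesulfonyloxy)-7-methyl-3-methylideneoct-6-en-1-yl]oxy}-3-methoxybenzoate
Conditions: MsCl, Et3N, CH2Cl2, –20 → 0 °C; used at once
Reagents that add atoms: methanesulfonyl chloride (MsCl), CS(=O)(=O)Cl
Why: O-sulfonylation (retention) turns the secondary alcohol into a leaving group, and the β-aryloxy group retards ionisation so the allylic mesylate can be handled cold.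

**Step 9**
Reactants: 14 2,3-dimethylbut-2-ene
Product: 17 2-hydroperoxy-2-methoxypropane, via primary ozonide 15 (not isolated), via acetone O-oxide 16 (not isolated)
Conditions: O3, CH2Cl2/MeOH (4:1), –78 °C; N2 purge; concentrate cold behind a shield and use as a solution
Reagents that add atoms: ozone, [O-][O+]=O; methanol, CO
Why: Criegee ozonolysis in a participating solvent, where cycloreversion of the primary ozonide gives acetone and a carbonyl oxide that methanol traps as the α-methoxy hydroperoxide.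

**Step 10**
Reactants: 13 methyl 4-{[(2R)-5-[(tert-butyldiphenylsilyl)oxy]-2-(methanesulfonyloxy)-7-methyl-3-methylideneoct-6-en-1-yl]oxy}-3-methoxybenzoate; 17 2-hydroperoxy-2-methoxypropane
Product: 18 methyl 4-{[(2S)-5-[(tert-butyldiphenylsilyl)oxy]-2-[(2-methoxypropan-2-yl)peroxy]-7-methyl-3-methylideneoct-6-en-1-yl]oxy}-3-methoxybenzoate
Conditions: 17 (3 equiv), CsOH·H2O (2.5 equiv), DMF, 0 °C → rt
Reagents that add atoms: none
Why: SN2 alkylation of the cesium peroxide (an α-effect nucleophile of low basicity) on the secondary mesylate goes with inversion, turning the (R)-mesylate into the (S)-peroxide already protected as a monoperoxyketal.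

**Step 11**
Reactants: 18 methyl 4-{[(2S)-5-[(tert-butyldiphenylsilyl)oxy]-2-[(2-methoxypropan-2-yl)peroxy]-7-methyl-3-methylideneoct-6-en-1-yl]oxy}-3-methoxybenzoate
Product: 19 methyl 4-{[(2S)-5-hydroxy-2-[(2-methoxypropan-2-yl)peroxy]-7-methyl-3-methylideneoct-6-en-1-yl]oxy}-3-methoxybenzoate
Conditions: TBAF/AcOH (1:1, 2 equiv), THF, 0 °C → rt
Reagents that add atoms: none
Why: Fluoride-mediated desilylation, buffered with acetic acid so the medium is too weakly basic for Kornblum–DeLaMare fragmentation of the secondary peroxide, which is itself inert to fluoride.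

**Step 12**
Reactants: 19 methyl 4-{[(2S)-5-hydroxy-2-[(2-methoxypropan-2-yl)peroxy]-7-methyl-3-methylideneoct-6-en-1-yl]oxy}-3-methoxybenzoate
Product: 20 methyl 3-methoxy-4-{[(2S)-2-[(2-methoxypropan-2-yl)peroxy]-7-methyl-3-methylidene-5-oxooct-6-en-1-yl]oxy}benzoate
Conditions: Dess–Martin periodinane (1.3 equiv), NaHCO3 (buffer), CH2Cl2, 0 °C → rt
Reagents that add atoms: none
Why: Dess–Martin oxidation of the secondary allylic alcohol under buffered, non-enolising conditions gives the ketone without moving the methylidene into conjugation and without touching the O–O bond.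

**Step 13**
Reactants: 20 methyl 3-methoxy-4-{[(2S)-2-[(2-methoxypropan-2-yl)peroxy]-7-methyl-3-methylidene-5-oxooct-6-en-1-yl]oxy}benzoate
Product: 21 methyl 4-{[(2S)-2-hydroperoxy-7-methyl-3-methylidene-5-oxooct-6-en-1-yl]oxy}-3-methoxybenzoate
Conditions: AcOH/THF/H2O (4:2:1), rt
Reagents that add atoms: none
Why: Mild acid hydrolysis of the monoperoxyketal cleaves only the ketal carbon–oxygen bonds, releasing the free hydroperoxide with the (S) configuration intact.

**Compound list**
1 | methyl (4S)-2,2-dimethyl-1,3-dioxolane-4-carboxylate | COC(=O)[C@@H]1COC(C)(C)O1 | starting material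
2 | (trimethylsilyl)methylmagnesium chloride | C[Si](C)(C)C[Mg]Cl | starting material
3 | 2-[(4S)-2,2-dimethyl-1,3-dioxolan-4-yl]-1,3-bis(trimethylsilyl)propan-2-ol | C[Si](C)(C)CC(O)(C[Si](C)(C)C)[C@@H]1COC(C)(C)O1 | intermediate
4 | (4R)-2,2-dimethyl-4-[3-(trimethylsilyl)prop-1-en-2-yl]-1,3-dioxolane | C=C(C[Si](C)(C)C)[C@@H]1COC(C)(C)O1 | intermediate
5 | 3-methylbut-2-enal | CC(C)=CC=O | starting material
6 | 2-[(4R)-2,2-dimethyl-1,3-dioxolan-4-yl]-6-methylhepta-1,5-dien-4-ol (C4 epimer mixture) | C=C(CC(O)C=C(C)C)[C@@H]1COC(C)(C)O1 | intermediate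
7 | tert-butyl({2-[(4R)-2,2-dimethyl-1,3-dioxolan-4-yl]-6-methylhepta-1,5-dien-4-yl}oxy)diphenylsilane | C=C(CC(O[Si](c1ccccc1)(c1ccccc1)C(C)(C)C)C=C(C)C)[C@@H]1COC(C)(C)O1 | intermediate
8 | (2R)-5-[(tert-butyldiphenylsilyl)oxy]-7-methyl-3-methylideneoct-6-ene-1,2-diol | C=C(CC(O[Si](c1ccccc1)(c1ccccc1)C(C)(C)C)C=C(C)C)[C@@H](O)CO | intermediate
9 | (2R)-5-[(tert-butyldiphenylsilyl)oxy]-2-hydroxy-7-methyl-3-methylideneoct-6-en-1-yl 4-methylbenzenesulfonate | C=C(CC(O[Si](c1ccccc1)(c1ccccc1)C(C)(C)C)C=C(C)C)[C@@H](O)COS(=O)(=O)c1ccc(C)cc1 | intermediate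
10 | tert-butyl({6-methyl-2-[(2R)-oxiran-2-yl]hepta-1,5-dien-4-yl}oxy)diphenylsilane | C=C(CC(O[Si](c1ccccc1)(c1ccccc1)C(C)(C)C)C=C(C)C)[C@@H]1CO1 | intermediate
11 | methyl 4-hydroxy-3-methoxybenzoate (methyl vanillate) | COC(=O)c1ccc(O)c(OC)c1 | starting material
12 | methyl 4-{[(2R)-5-[(tert-butyldiphenylsilyl)oxy]-2-hydroxy-7-methyl-3-methylideneoct-6-en-1-yl]oxy}-3-methoxybenzoate | C=C(CC(O[Si](c1ccccc1)(c1ccccc1)C(C)(C)C)C=C(C)C)[C@@H](O)COc1ccc(C(=O)OC)cc1OC | intermediate
13 | methyl 4-{[(2R)-5-[(tert-butyldiphenylsilyl)oxy]-2-(methanesulfonyloxy)-7-methyl-3-methylideneoct-6-en-1-yl]oxy}-3-methoxybenzoate | C=C(CC(O[Si](c1ccccc1)(c1ccccc1)C(C)(C)C)C=C(C)C)[C@@H](OS(C)(=O)=O)COc1ccc(C(=O)OC)cc1OC | intermediate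
14 | 2,3-dimethylbut-2-ene | CC(C)=C(C)C | starting material
15 | 4,4,5,5-tetramethyl-1,2,3-trioxolane (primary ozonide) | CC1(C)OOOC1(C)C | intermediate
16 | propan-2-one O-oxide (acetone O-oxide) | CC(C)=[O+][O-] | intermediate
17 | 2-hydroperoxy-2-methoxypropane (2-methoxyprop-2-yl hydroperoxide) | COC(C)(C)OO | intermediate
18 | methyl 4-{[(2S)-5-[(tert-butyldiphenylsilyl)oxy]-2-[(2-methoxypropan-2-yl)peroxy]-7-methyl-3-methylideneoct-6-en-1-yl]oxy}-3-methoxybenzoate | C=C(CC(O[Si](c1ccccc1)(c1ccccc1)C(C)(C)C)C=C(C)C)[C@H](OOC(C)(C)OC)COc1ccc(C(=O)OC)cc1OC | intermediate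
19 | methyl 4-{[(2S)-5-hydroxy-2-[(2-methoxypropan-2-yl)peroxy]-7-methyl-3-methylideneoct-6-en-1-yl]oxy}-3-methoxybenzoate | C=C(CC(O)C=C(C)C)[C@H](OOC(C)(C)OC)COc1ccc(C(=O)OC)cc1OC | intermediate
20 | methyl 3-methoxy-4-{[(2S)-2-[(2-methoxypropan-2-yl)peroxy]-7-methyl-3-methylidene-5-oxooct-6-en-1-yl]oxy}benzoate | C=C(CC(=O)C=C(C)C)[C@H](OOC(C)(C)OC)COc1ccc(C(=O)OC)cc1OC | intermediate
21 | methyl 4-{[(2S)-2-hydroperoxy-7-methyl-3-methylidene-5-oxooct-6-en-1-yl]oxy}-3-methoxybenzoate | C=C(CC(=O)C=C(C)C)[C@@H](COc1ccc(C(=O)OC)cc1OC)OO | target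

**Totals and risk**
Total step count: 13 (12 on the main line plus step 9, which prepares the peroxide reagent). Longest linear sequence: 12 steps, from 1 to 21 through steps 1–8 and 10–13.

The three steps most likely to fail:

Step 10, the peroxide SN2 on the secondary allylic mesylate. The bulky peroxyketal anion may instead attack the terminal methylidene carbon (SN2′), cause E2 toward the aryloxydiene, or erode the ee. The fallback changes the order of events: the C–OO bond is made with unprotected hydrogen peroxide and protection follows. It sets out from 13. A large excess of anhydrous H2O2 with CsOH·H2O in THF/DMF at 0 °C gives, with inversion, methyl 4-{[(2S)-5-[(tert-butyldiphenylsilyl)oxy]-2-hydroperoxy-7-methyl-3-methylideneoct-6-en-1-yl]oxy}-3-methoxybenzoate F4; the much smaller nucleophile favours direct attack at the branched carbon. F4 is then capped in a separate operation (2-methoxypropene, cat. PPTS, CH2Cl2, 0 °C) and the route is rejoined at 18.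

Step 2, the Sakurai key step. The Lewis acid may ionise the doubly allylic product, attack the acetonide, or promote a Prins reaction with a second aldehyde. The fallback swaps Lewis-acid allylsilane chemistry for a neutral Barbier allylation. It sets out from 4. Bromodesilylation (NBS, propylene oxide, CH2Cl2, –78 → 0 °C) gives (4R)-4-(3-bromoprop-1-en-2-yl)-2,2-dimethyl-1,3-dioxolane F1. Treating F1 and aldehyde 5 with In powder in THF/H2O at rt gives clean 1,2-addition and comes back to the route at 6.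

Step 7, the regiochemistry of the vinyl epoxide opening. The phenoxide could attack the allylic carbon or add SN2′. The fallback avoids the epoxide altogether and sets out from tosylate 9. Silylation (TESOTf, 2,6-lutidine, CH2Cl2, –78 °C) gives (2R)-5-[(tert-butyldiphenylsilyl)oxy]-7-methyl-3-methylidene-2-[(triethylsilyl)oxy]oct-6-en-1-yl 4-methylbenzenesulfonate F2. Direct SN2 displacement of the primary tosylate by 11 (Cs2CO3, DMF, 60 °C) gives methyl 4-{[(2R)-5-[(tert-butyldiphenylsilyl)oxy]-7-methyl-3-methylidene-2-[(triethylsilyl)oxy]oct-6-en-1-yl]oxy}-3-methoxybenzoate F3. Selective removal of the triethylsilyl group (AcOH/THF/H2O, rt) returns to 12.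

**Further compounds**
F1 | step 2 | (4R)-4-(3-bromoprop-1-en-2-yl)-2,2-dimethyl-1,3-dioxolane | C=C(CBr)[C@@H]1COC(C)(C)O1
F2 | step 7 | (2R)-5-[(tert-butyldiphenylsilyl)oxy]-7-methyl-3-methylidene-2-[(triethylsilyl)oxy]oct-6-en-1-yl 4-methylbenzenesulfonate | C=C(CC(O[Si](c1ccccc1)(c1ccccc1)C(C)(C)C)C=C(C)C)[C@@H](O[Si](CC)(CC)CC)COS(=O)(=O)c1ccc(C)cc1
F3 | step 7 | methyl 4-{[(2R)-5-[(tert-butyldiphenylsilyl)oxy]-7-methyl-3-methylidene-2-[(triethylsilyl)oxy]oct-6-en-1-yl]oxy}-3-methoxybenzoate | C=C(CC(O[Si](c1ccccc1)(c1ccccc1)C(C)(C)C)C=C(C)C)[C@@H](O[Si](CC)(CC)CC)COc1ccc(C(=O)OC)cc1OC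
F4 | step 10 | methyl 4-{[(2S)-5-[(tert-butyldiphenylsilyl)oxy]-2-hydroperoxy-7-methyl-3-methylideneoct-6-en-1-yl]oxy}-3-methoxybenzoate | C=C(CC(O[Si](c1ccccc1)(c1ccccc1)C(C)(C)C)C=C(C)C)[C@H](OO)COc1ccc(C(=O)OC)cc1OC
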